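**Plan**

Locants: ring A is the benzo ring (C4a, C5–C8, C8a), ring B the dihydro ring (C1–C4), primed atoms belong to the pyranone. Retrosynthetically the catechol and the three acids are masked (C7 methyl ether, alkyl esters), then ring B is cut at C1–C8a and C1–C2.
Enabling feature: C1 carries ring A carbon C8a (para to the C6 hydroxyl), C2 (α to an ester, allylic to C3=C4) and pyranone carbon C4′. C1 is therefore the formyl carbon of a 4-formyl-2-pyranone alkylated twice, and the C6 hydroxyl lets the second alkylation run through a para-quinone methide.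
Forward: ring A is bought as isovanillin, and a Stobbe condensation attaches the C2–C3–C4 succinate arm as the (E)-alkene. The pyranone ring is built from diethyl oxalate and ethyl 3-methylbut-2-enoate, and its C4′ methyl is oxidised to the aldehyde.
Ring B is closed last by joining the two halves in one flask; O-demethylation and ester hydrolysis finish the synthesis.
Stereochemistry: C1 is set in the ring closure by a chiral phosphoric acid. C2 follows as trans (transition-state preference, and C2 remains epimerisable toward the more stable trans isomer); the alkene geometry comes from the Stobbe step.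

Key step: step 6

Assumption: one enantiomer of the phosphoric acid is taken to deliver the (1R,2S) product; a calibration run settles the choice.

**Route**

Step 1
Reactants: 1 isovanillin (3-hydroxy-4-methoxybenzaldehyde)
Product: 2 4-methoxy-3-(methoxymethoxy)benzaldehyde
Conditions: MOMCl, i-Pr2NEt, CH2Cl2, 0 °C to rt
Reagents that add atoms: chloromethyl methyl ether (MOMCl), COCCl
Why: Base-mediated O-alkylation of the phenol (methoxymethyl ether formation) masks the acidic hydroxyl, which would otherwise consume methoxide and retard the Stobbe condensation, as an acetal that is inert to alkoxide.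

Step 2
Reactants: 2 4-methoxy-3-(methoxymethoxy)benzaldehyde; 3 dimethyl succinate
Product: 4 (E)-3-(methoxycarbonyl)-4-[4-methoxy-3-(methoxymethoxy)phenyl]but-3-enoic acid
Conditions: NaOMe, MeOH, reflux; then cold 1 M HCl to pH 3
Reagents that add atoms: none
Why: Stobbe condensation (aldol addition, lactonisation to the paraconate ester, E1cB ring opening) should give the half-ester with the free acid on the CH2 arm and the (E)-alkene in which the aryl ring and the CH2 group are cis, as the later ring closure requires.

Step 3
Reactants: 4 (E)-3-(methoxycarbonyl)-4-[4-methoxy-3-(methoxymethoxy)phenyl]but-3-enoic acid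
Product: 5 dimethyl (E)-2-(3-hydroxy-4-methoxybenzylidene)succinate
Conditions: HCl (1.25 M in MeOH), 50 °C
Reagents that add atoms: methanol, CO
Why: Fischer esterification of the acid in methanolic HCl, which also cleaves the methoxymethyl acetal by acid-catalysed acetal exchange, so that one operation should deliver the diester with the free C6 hydroxyl.

Step 4
Reactants: 6 ethyl 3-methylbut-2-enoate; 7 diethyl oxalate
Product: 9 ethyl 4-methyl-2-oxo-2H-pyran-6-carboxylate, via potassium dienolate 8 (not isolated)
Conditions: KOEt, EtOH–Et2O, 0 °C to rt; AcOH; then TsOH·H2O (cat.), PhMe, reflux (−EtOH)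
Reagents that add atoms: none
Why: Vinylogous Claisen condensation of the γ-deprotonated ester with diethyl oxalate gives the hydroxymuconate-type dienolate, whose enol oxygen lactonises onto the cis-disposed ester under acid with loss of ethanol, the classical oxalylcrotonate route to 2-pyranone-6-carboxylates.

Step 5
Reactants: 9 ethyl 4-methyl-2-oxo-2H-pyran-6-carboxylate
Product: 10 ethyl 4-formyl-2-oxo-2H-pyran-6-carboxylate
Conditions: SeO2 (1.3 equiv), 1,4-dioxane, 100 °C
Reagents that add atoms: selenium dioxide, O=[Se]=O
Why: Riley oxidation: the C4′ methyl is the vinylogous α-position of the lactone carbonyl and should be oxidised by SeO2 through an ene reaction and [2,3]-sigmatropic shift to the aldehyde, as is established for 4-methylcoumarins and methyl-2-pyranones.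

Step 6
Reactants: 5 dimethyl (E)-2-(3-hydroxy-4-methoxybenzylidene)succinate; 10 ethyl 4-formyl-2-oxo-2H-pyran-6-carboxylate
Product: 13 dimethyl (1R,2S)-1-[6-(ethoxycarbonyl)-2-oxo-2H-pyran-4-yl]-6-hydroxy-7-methoxy-1,2-dihydronaphthalene-2,3-dicarboxylate, via diarylcarbinol 11 (not isolated), via para-quinone methide 12 (not isolated)
Conditions: TRIP [3,3′-bis(2,4,6-triisopropylphenyl)-1,1′-binaphthyl-2,2′-diyl hydrogen phosphate] (10 mol %; the enantiomer that gives (1R,2S)-13), 5 Å MS, PhCF3, 50 °C; 5 added slowly to 10 (1.5 equiv)
Reagents that add atoms: none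
Why: Proposed new method: the phosphoric acid activates the electron-poor aldehyde of 10 for Friedel–Crafts hydroxyalkylation of phenol 5 at the ring carbon para to the hydroxyl (the future C8a), carbinol 11 loses water to para-quinone methide 12 because the C6 hydroxyl can become the quinone carbonyl, and the C2 methylene, acidified by its own ester and as the ε-position of the dienone O=C6–C5=C4a–C4=C3, is enolised by the phosphate and adds to C1 in a 1,6-addition that restores ring A. The closest known reactions are chiral phosphoric acid-catalysed 1,6-additions of carbon nucleophiles to para-quinone methides generated in situ from para-hydroxybenzyl alcohols and the acid-mediated hydroxyalkylation of phenols by aldehydes; an ester dienol as the nucleophile and the merger of both events in one flask are untested. Ring B closes in a 6-endo-trig mode (C2 onto C1 of the exocyclic C1=C8a bond), which can equally be viewed as a 6π-electrocyclisation of the trienol tautomer of 12. The C1 stereocentre is set by the chiral phosphate, ion-paired or hydrogen-bonded to the quinone methide oxygen and to the dienol so that one face of C1 is shielded; C2 follows as trans because the half-chair transition state keeps the pyranone and the C2 ester apart and C2 stays epimerisable toward the more stable trans isomer. The step needs regioselection for C8a over C5 and C8 (para to the free hydroxyl and less hindered than the position between hydroxyl and side chain, as in phenolic Pictet–Spengler closures), capture of 12 by C2 in preference to a second phenol molecule (slow addition of 5 to an excess of 10), and the (E)-alkene from step 2, which holds C2 beside C8a.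

Step 7
Reactants: 13 dimethyl (1R,2S)-1-[6-(ethoxycarbonyl)-2-oxo-2H-pyran-4-yl]-6-hydroxy-7-methoxy-1,2-dihydronaphthalene-2,3-dicarboxylate
Product: 14 dimethyl (1R,2S)-1-[6-(ethoxycarbonyl)-2-oxo-2H-pyran-4-yl]-6,7-dihydroxy-1,2-dihydronaphthalene-2,3-dicarboxylate
Conditions: BBr3 (3 equiv), CH2Cl2, −78 to −20 °C; then H2O
Reagents that add atoms: none
Why: Lewis acid-mediated aryl methyl ether cleavage, in which the neighbouring phenol binds boron and bromide attacks the methyl group at low temperature, conditions under which the alkyl esters, the pyranone and both stereocentres are expected to stay untouched.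

Step 8
Reactants: 14 dimethyl (1R,2S)-1-[6-(ethoxycarbonyl)-2-oxo-2H-pyran-4-yl]-6,7-dihydroxy-1,2-dihydronaphthalene-2,3-dicarboxylate
Product: 15 (1R,2S)-1-(6-carboxy-2-oxo-2H-pyran-4-yl)-6,7-dihydroxy-1,2-dihydronaphthalene-2,3-dicarboxylic acid
Conditions: 6 M aq. HCl–1,4-dioxane (1:1), 80 °C, degassed, argon
Reagents that add atoms: water, O
Why: Acid-catalysed ester hydrolysis (acyl–oxygen cleavage) is used because hydroxide would open the 2-pyranone, while the acid-stable pyranone, the C3=C4 alkene and the trans C1/C2 relationship (the thermodynamic one at the epimerisable C2) are expected to survive when air is excluded.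

**Compound list**

1 | isovanillin (3-hydroxy-4-methoxybenzaldehyde) | COc1ccc(C=O)cc1O | starting material
2 | 4-methoxy-3-(methoxymethoxy)benzaldehyde | COCOc1cc(C=O)ccc1OC | intermediate
3 | dimethyl succinate | COC(=O)CCC(=O)OC | starting material
4 | (E)-3-(methoxycarbonyl)-4-[4-methoxy-3-(methoxymethoxy)phenyl]but-3-enoic acid | OC(=O)C/C(C(=O)OC)=C\c1ccc(OC)c(OCOC)c1 | intermediate
5 | dimethyl (E)-2-(3-hydroxy-4-methoxybenzylidene)succinate | COC(=O)C/C(C(=O)OC)=C\c1ccc(OC)c(O)c1 | intermediate
6 | ethyl 3-methylbut-2-enoate | CCOC(=O)C=C(C)C | starting material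
7 | diethyl oxalate | CCOC(=O)C(=O)OCC | starting material
8 | potassium dienolate (not isolated): potassium (2Z,4Z)-1,6-diethoxy-4-methyl-1,6-dioxohexa-2,4-dien-2-olate | CCOC(=O)/C([O-])=C/C(C)=C\C(=O)OCC.[K+] | intermediate
9 | ethyl 4-methyl-2-oxo-2H-pyran-6-carboxylate | CCOC(=O)c1cc(C)cc(=O)o1 | intermediate
10 | ethyl 4-formyl-2-oxo-2H-pyran-6-carboxylate | CCOC(=O)c1cc(C=O)cc(=O)o1 | intermediate
11 | diarylcarbinol (not isolated, either configuration at the carbinol carbon): dimethyl (E)-2-{2-[(6-ethoxycarbonyl-2-oxo-2H-pyran-4-yl)(hydroxy)methyl]-5-hydroxy-4-methoxybenzylidene}succinate | COC(=O)C/C(C(=O)OC)=C\c1cc(O)c(OC)cc1C(O)c1cc(C(=O)OCC)oc(=O)c1 | intermediate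
12 | para-quinone methide (not isolated, drawn with the pyranone turned away from the alkenyl arm): dimethyl (E)-2-({6-[(6-ethoxycarbonyl-2-oxo-2H-pyran-4-yl)methylidene]-4-methoxy-3-oxocyclohexa-1,4-dien-1-yl}methylidene)succinate | COC(=O)C/C(C(=O)OC)=C\C1=CC(=O)C(OC)=C/C1=C\c1cc(C(=O)OCC)oc(=O)c1 | intermediate
13 | dimethyl (1R,2S)-1-[6-(ethoxycarbonyl)-2-oxo-2H-pyran-4-yl]-6-hydroxy-7-methoxy-1,2-dihydronaphthalene-2,3-dicarboxylate | COC(=O)C1=Cc2cc(O)c(OC)cc2[C@@H](c2cc(C(=O)OCC)oc(=O)c2)[C@@H]1C(=O)OC | intermediate
14 | dimethyl (1R,2S)-1-[6-(ethoxycarbonyl)-2-oxo-2H-pyran-4-yl]-6,7-dihydroxy-1,2-dihydronaphthalene-2,3-dicarboxylate | COC(=O)C1=Cc2cc(O)c(O)cc2[C@@H](c2cc(C(=O)OCC)oc(=O)c2)[C@@H]1C(=O)OC | intermediate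
15 | (1R,2S)-1-(6-carboxy-2-oxo-2H-pyran-4-yl)-6,7-dihydroxy-1,2-dihydronaphthalene-2,3-dicarboxylic acid | O=C(O)C1=Cc2cc(O)c(O)cc2[C@@H](c2cc(C(=O)O)oc(=O)c2)[C@@H]1C(=O)O | target

**Step count and risks**

Total step count: 8. Longest linear sequence: 6 steps (1, 2, 3, 6, 7, 8); the pyranone branch (steps 4 and 5) joins at step 6.

Steps most likely to fail:

Step 6 (proposed new method). The aldehyde may not engage C8a under the weak acid, the quinone methide may be intercepted by a second phenol molecule, enolisation at C2 may be too slow, or the catalyst may not discriminate the faces of C1. The fallback uses known reactions and makes C1–C2 first; it sets out from 4 and 10 and comes back at 13. Acid 4 is methylated (MeI, K2CO3, DMF) to dimethyl (E)-2-[4-methoxy-3-(methoxymethoxy)benzylidene]succinate F1. Its lithium dienolate (LDA, THF, −78 °C, AcOH quench) undergoes α-aldol addition to aldehyde 10 to give dimethyl (E)-2-{[6-(ethoxycarbonyl)-2-oxo-2H-pyran-4-yl](hydroxy)methyl}-3-[4-methoxy-3-(methoxymethoxy)benzylidene]succinate F2 as a diastereomer mixture. MsCl and Et3N in CH2Cl2 at 0 °C convert it into the methanesulfonate of this alcohol F3, which eliminates with further Et3N to dimethyl (2E,3E)-2-{[6-(ethoxycarbonyl)-2-oxo-2H-pyran-4-yl]methylidene}-3-[4-methoxy-3-(methoxymethoxy)benzylidene]succinate F4. TfOH in CH2Cl2 at 0 °C removes the acetal and brings about the known Friedel–Crafts conjugate cyclisation of bis-arylidene succinates to trans-1-aryl-1,2-dihydronaphthalene-2,3-dicarboxylates. This should give 13 as a racemate with its enantiomer, dimethyl (1S,2R)-1-[6-(ethoxycarbonyl)-2-oxo-2H-pyran-4-yl]-6-hydroxy-7-methoxy-1,2-dihydronaphthalene-2,3-dicarboxylate F5, and preparative HPLC on a chiral stationary phase returns the route to 13.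

Step 5. Over-oxidation to the carboxylic acid or breakdown of the pyranone at the temperature the selenium dioxide oxidation needs. The fallback sets out from 9 and comes back at 10: Wohl–Ziegler bromination (NBS, AIBN cat., PhCF3, reflux) gives ethyl 4-(bromomethyl)-2-oxo-2H-pyran-6-carboxylate F6, which N-methylmorpholine N-oxide in MeCN at rt oxidises to aldehyde 10 (amine-oxide variant of the Kornblum oxidation).

Step 8. Loss of enantiopurity at C1 in hot acid (reversible opening of the C1–C2 bond through the quinone methide, or enolisation toward the pyranone), aromatisation of ring B, or incomplete hydrolysis of the hindered conjugated esters. The fallback sets out from 14 and comes back at 15 without hydrolysis: excess BBr3 in CH2Cl2 (−78 °C to rt) removes the three ester alkyl groups by bromide attack at the O-alkyl carbons, a known non-hydrolytic ester cleavage that needs no heating, and aqueous work-up gives 15. This fallback makes no new compound (F0).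

Further compounds
F1 | step 6 | dimethyl (E)-2-[4-methoxy-3-(methoxymethoxy)benzylidene]succinate | COC(=O)C/C(C(=O)OC)=C\c1ccc(OC)c(OCOC)c1
F2 | step 6 | dimethyl (E)-2-{[6-(ethoxycarbonyl)-2-oxo-2H-pyran-4-yl](hydroxy)methyl}-3-[4-methoxy-3-(methoxymethoxy)benzylidene]succinate (diastereomer mixture) | COC(=O)C(C(O)c1cc(C(=O)OCC)oc(=O)c1)/C(C(=O)OC)=C\c1ccc(OC)c(OCOC)c1
F3 | step 6 | methanesulfonate of F2 | COC(=O)C(C(OS(C)(=O)=O)c1cc(C(=O)OCC)oc(=O)c1)/C(C(=O)OC)=C\c1ccc(OC)c(OCOC)c1
F4 | step 6 | dimethyl (2E,3E)-2-{[6-(ethoxycarbonyl)-2-oxo-2H-pyran-4-yl]methylidene}-3-[4-methoxy-3-(methoxymethoxy)benzylidene]succinate | COc1ccc(cc1OCOC)/C=C(/C(=O)OC)\C(C(=O)OC)=C/c1cc(C(=O)OCC)oc(=O)c1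
F5 | step 6 | dimethyl (1S,2R)-1-[6-(ethoxycarbonyl)-2-oxo-2H-pyran-4-yl]-6-hydroxy-7-methoxy-1,2-dihydronaphthalene-2,3-dicarboxylate | COC(=O)C1=Cc2cc(O)c(OC)cc2[C@H](c2cc(C(=O)OCC)oc(=O)c2)[C@H]1C(=O)OC
F6 | step 5 | ethyl 4-(bromomethyl)-2-oxo-2H-pyran-6-carboxylate | CCOC(=O)c1cc(CBr)cc(=O)o1
F0 | step 8 | none | none
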